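**Assumption (remark on the chemistry):** the stereodescriptors of the SMILES are taken as written. They describe a cis-2,3-dihydrobenzofuran (2R,3R) and an oxolane whose aryl, hydroxymethyl and arylmethyl groups are all cis, with the tertiary OH trans to them (3S,4R,5R as an oxolan-3-ol). Both rings are therefore built by kinetically controlled, face-selective steps, and strong acid or base is avoided afterwards.

## Retrosynthetic overview

1. Target ⇐ desilylation ⇐ all-cis oxolane ⇐ hydroxyl-directed syn-hydrogenation of a 4-hydroxy-4,5-dihydrofuran-3-carbaldehyde (sets the aryl- and CH2OH-bearing carbons together), then hydride reduction of the formyl group and the benzofuran ester.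
2. Key disconnection: dihydrofuran ⇐ aryl propynal + 1-hydroxy-3-arylpropan-2-one by a chiral-amine oxa-Michael/aldol [3+2] annulation that forms the ring O–C(aryl) bond and the C–C bond to the carbinol carbon. Enabling feature (oxolane numbered O1, C2 aryl, C3, C4 carbinol, C5): O1–C5H2–C4(OH) is a masked α-hydroxy ketone (C4 = carbonyl carbon), and C2(aryl)–C3–CH2OH is a masked β-aryl ynal (C2 = β-carbon, C3 = α-carbon, CH2OH = formyl).
3. cis-Dihydrobenzofuran ⇐ aryl diazoacetate by enantioselective rhodium-carbenoid 1,5-C–H insertion into the benzylic ether CH2; diazo ester ⇐ aryl iodide + ethyl diazoacetate; ether ⇐ Mitsunobu coupling of a vanillin-derived benzyl alcohol with 4-bromo-2-iodo-6-methoxyphenol.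
4. Hydroxy ketone ⇐ homovanillic acid chloride + tris(trimethylsilyloxy)ethylene.
5. Ring order: dihydrobenzofuran ring (step 6), dihydrofuran ring (step 11), saturated oxolane (step 12).

Key step: step 11

## Route

Step 1
Reactants: 1 vanillin
Product: 2 3-methoxy-4-(triisopropylsilyloxy)benzaldehyde
Conditions: TIPSCl, imidazole, DMF, rt
Reagents that add atoms: triisopropylsilyl chloride, CC(C)[Si](Cl)(C(C)C)C(C)C
Why: Imidazole-promoted silylation of the phenol gives an aryl TIPS ether that should survive every later step and leave with fluoride at the end.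

Step 2
Reactants: 2 3-methoxy-4-(triisopropylsilyloxy)benzaldehyde
Product: 3 [3-methoxy-4-(triisopropylsilyloxy)phenyl]methanol
Conditions: NaBH4, MeOH–THF, 0 °C
Reagents that add atoms: none
Why: Borohydride reduction of the aldehyde to the benzylic alcohol should leave the aryl silyl ether intact.

Step 3
Reactants: 4 4-bromo-2-methoxyphenol
Product: 5 4-bromo-2-iodo-6-methoxyphenol
Conditions: NIS, p-TsOH·H2O (10 mol %), MeCN, rt
Reagents that add atoms: N-iodosuccinimide, O=C1CCC(=O)N1I
Why: Electrophilic aromatic iodination is directed by the hydroxyl group to its only free ortho position, the para position being blocked by bromine.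

Step 4
Reactants: 3 [3-methoxy-4-(triisopropylsilyloxy)phenyl]methanol; 5 4-bromo-2-iodo-6-methoxyphenol
Product: 6 5-bromo-1-iodo-3-methoxy-2-{[3-methoxy-4-(triisopropylsilyloxy)phenyl]methoxy}benzene
Conditions: PPh3, DIAD, THF, 0 °C to rt
Reagents that add atoms: none
Why: Mitsunobu etherification of the acidic ortho-halophenol with the primary benzylic alcohol runs under neutral conditions that should spare the aryl silyl ether.

Step 5
Reactants: 6 5-bromo-1-iodo-3-methoxy-2-{[3-methoxy-4-(triisopropylsilyloxy)phenyl]methoxy}benzene; 7 ethyl diazoacetate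
Product: 8 ethyl 2-(5-bromo-3-methoxy-2-{[3-methoxy-4-(triisopropylsilyloxy)phenyl]methoxy}phenyl)-2-diazoacetate
Conditions: Pd(PPh3)4 (5 mol %), Ag2CO3 (0.5 equiv), Et3N (1.3 equiv), toluene, rt
Reagents that add atoms: none
Why: Palladium-catalysed cross-coupling of an aryl iodide with an acceptor diazo ester keeps the diazo group, and at room temperature oxidative addition should occur at C–I only, leaving C–Br untouched.

Step 6
Reactants: 8 ethyl 2-(5-bromo-3-methoxy-2-{[3-methoxy-4-(triisopropylsilyloxy)phenyl]methoxy}phenyl)-2-diazoacetate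
Product: 9 ethyl (2R,3S)-5-bromo-7-methoxy-2-[3-methoxy-4-(triisopropylsilyloxy)phenyl]-2,3-dihydro-1-benzofuran-3-carboxylate (2,3-cis)
Conditions: Rh2(S-PTTL)4 (2 mol %), toluene, −60 °C
Reagents that add atoms: none
Why: Intramolecular 1,5-C–H insertion of the rhodium carbenoid into the electron-rich benzylic ether C–H closes the dihydrofuran ring; the concerted insertion should give the kinetic cis isomer, and the chiral carboxylate ligands select the enantiotopic C–H in the (2R) sense expected for this catalyst family with 2-(benzyloxy)aryl diazoacetates.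

Step 7
Reactants: 9 ethyl (2R,3S)-5-bromo-7-methoxy-2-[3-methoxy-4-(triisopropylsilyloxy)phenyl]-2,3-dihydro-1-benzofuran-3-carboxylate; 10 propargyl alcohol
Product: 11 ethyl (2R,3S)-5-(3-hydroxyprop-1-yn-1-yl)-7-methoxy-2-[3-methoxy-4-(triisopropylsilyloxy)phenyl]-2,3-dihydro-1-benzofuran-3-carboxylate
Conditions: Pd(PhCN)2Cl2 (3 mol %), [HP(t-Bu)3]BF4 (6 mol %), CuI (2 mol %), i-Pr2NH, 1,4-dioxane, rt
Reagents that add atoms: none
Why: Sonogashira coupling with the tri-tert-butylphosphine system should couple the electron-rich aryl bromide at room temperature, where the amine base is too weak to epimerise the cis ester.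

Step 8
Reactants: 11 ethyl (2R,3S)-5-(3-hydroxyprop-1-yn-1-yl)-7-methoxy-2-[3-methoxy-4-(triisopropylsilyloxy)phenyl]-2,3-dihydro-1-benzofuran-3-carboxylate
Product: 12 ethyl (2R,3S)-7-methoxy-2-[3-methoxy-4-(triisopropylsilyloxy)phenyl]-5-(3-oxoprop-1-yn-1-yl)-2,3-dihydro-1-benzofuran-3-carboxylate
Conditions: activated MnO2 (15 equiv), CH2Cl2, rt
Reagents that add atoms: none
Why: Activated MnO2 oxidises the propargylic alcohol to the ynal under neutral conditions without touching the ester or the stereocentres.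

Step 9
Reactants: 13 homovanillic acid
Product: 15 2-[3-methoxy-4-(triisopropylsilyloxy)phenyl]acetic acid, via bis-silylated homovanillate 14 (not isolated)
Conditions: TIPSCl (2.2 equiv), imidazole, DMF, rt; then AcOH–THF–H2O, rt
Reagents that add atoms: triisopropylsilyl chloride, CC(C)[Si](Cl)(C(C)C)C(C)C
Why: Exhaustive silylation followed by selective hydrolysis of the much more labile silyl ester should give the free acid with the phenol protected.

Step 10
Reactants: 15 2-[3-methoxy-4-(triisopropylsilyloxy)phenyl]acetic acid; 16 tris(trimethylsilyloxy)ethylene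
Product: 19 1-hydroxy-3-[3-methoxy-4-(triisopropylsilyloxy)phenyl]propan-2-one, via acid chloride 17 (not isolated), via silylated keto ester adduct 18 (not isolated)
Conditions: (COCl)2, DMF (cat.), CH2Cl2, 0 °C to rt; evaporate; 16 (2.2 equiv), neat, 95 °C; then 0.5 M HCl, THF–H2O, 60 °C
Reagents that add atoms: none
Why: C-acylation of the ketene tris(silyl) acetal by the acid chloride, then acidic hydrolysis and decarboxylation of the α-hydroxy-β-keto acid, is a known one-pot conversion of acid chlorides into hydroxymethyl ketones that the aryl TIPS ether should tolerate.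

Step 11
Reactants: 12 ethyl (2R,3S)-7-methoxy-2-[3-methoxy-4-(triisopropylsilyloxy)phenyl]-5-(3-oxoprop-1-yn-1-yl)-2,3-dihydro-1-benzofuran-3-carboxylate; 19 1-hydroxy-3-[3-methoxy-4-(triisopropylsilyloxy)phenyl]propan-2-one (1.5 equiv)
Product: 20 ethyl (2R,3S)-5-[(4S)-3-formyl-4-hydroxy-4-{[3-methoxy-4-(triisopropylsilyloxy)phenyl]methyl}-4,5-dihydrofuran-2-yl]-7-methoxy-2-[3-methoxy-4-(triisopropylsilyloxy)phenyl]-2,3-dihydro-1-benzofuran-3-carboxylate
Conditions: (S)-α,α-diphenylprolinol trimethylsilyl ether (20 mol %), toluene, 0 °C to rt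
Reagents that add atoms: none
Why: Proposed new method: the amine condenses with ynal 12 to an alkynyl iminium ion, the primary hydroxyl of 19 adds to its β-carbon (oxa-Michael) to give a β-alkoxy allenamine, the allenamine α-carbon attacks the tethered ketone (intramolecular aldol), and hydrolysis of the resulting β-alkoxy iminium ion releases 20 and the catalyst, a formal [3+2] annulation that makes the ring O–C(aryl) bond and the C–C bond to the carbinol carbon in one operation. The closest known reaction type is the iminium–allenamine oxa-Michael/aldol cascade of alkynals with 2-hydroxyaryl ketones and keto esters (4H-chromen-4-ols with a tertiary carbinol centre), supported by the amine- or phosphine-mediated oxa-Michael/aldol annulation of α-hydroxy ketones with activated alkynes; new is an aliphatic α-hydroxy ketone under chiral secondary-amine control. The dihydrofuran ring closes by a 5-exo-trig aldol addition in which the enamine C=C is exocyclic to the new ring (enolexo mode), and the nucleophilic lobe lies in the plane that holds the ether oxygen, so the tether should reach the ketone without strain. The single new stereocentre, the tertiary carbinol C4, is controlled by the catalyst: the diphenyl(trimethylsilyloxy)methyl group blocks one face of the allenamine, the alkoxy tether reacts from the open face, and the ketone is expected to turn its oxygen toward the developing iminium nitrogen and its arylmethyl group away from the pyrrolidine, which leads to (4S). The step needs O- before C-addition (the α-keto hydroxyl is the only free heteroatom nucleophile, every other oxygen being silylated, etherified or an ester, and the benzylic enol of 19 is a poor donor without base), 1,4- before 1,2-addition (iminium activation) and ring closure before protonation of the allenamine (aprotic toluene, no acid co-catalyst).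

Step 12
Reactants: 20 ethyl (2R,3S)-5-[(4S)-3-formyl-4-hydroxy-4-{[3-methoxy-4-(triisopropylsilyloxy)phenyl]methyl}-4,5-dihydrofuran-2-yl]-7-methoxy-2-[3-methoxy-4-(triisopropylsilyloxy)phenyl]-2,3-dihydro-1-benzofuran-3-carboxylate
Product: 22 (3S,4R,5R)-5-[(2R,3R)-3-(hydroxymethyl)-7-methoxy-2-[3-methoxy-4-(triisopropylsilyloxy)phenyl]-2,3-dihydro-1-benzofuran-5-yl]-4-(hydroxymethyl)-3-{[3-methoxy-4-(triisopropylsilyloxy)phenyl]methyl}oxolan-3-ol, via saturated aldehyde 21 (not isolated)
Conditions: H2 (50 bar), [Ir(cod)(PCy3)(py)]PF6 (10 mol %), CH2Cl2, rt; evaporate; LiAlH4, THF, −78 to 0 °C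
Reagents that add atoms: none
Why: Hydroxyl-directed homogeneous hydrogenation should deliver both hydrogens syn from the face of the tertiary OH (also the less hindered face, anti to the arylmethyl group), which sets the aryl- and formyl-bearing carbons together and places aryl, formyl and arylmethyl all cis; LiAlH4 then reduces the epimerisable β-hydroxy aldehyde at −78 °C before it can equilibrate and, on warming, the cis ethyl ester to the second hydroxymethyl group.

Step 13
Reactants: 22 (3S,4R,5R)-5-[(2R,3R)-3-(hydroxymethyl)-7-methoxy-2-[3-methoxy-4-(triisopropylsilyloxy)phenyl]-2,3-dihydro-1-benzofuran-5-yl]-4-(hydroxymethyl)-3-{[3-methoxy-4-(triisopropylsilyloxy)phenyl]methyl}oxolan-3-ol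
Product: 23 (3S,4R,5R)-5-[(2R,3R)-2-(4-hydroxy-3-methoxyphenyl)-3-(hydroxymethyl)-7-methoxy-2,3-dihydro-1-benzofuran-5-yl]-3-[(4-hydroxy-3-methoxyphenyl)methyl]-4-(hydroxymethyl)oxolan-3-ol (CNP0284796.1)
Conditions: Bu4NF (2.5 equiv), AcOH (2.5 equiv), THF, 0 °C
Reagents that add atoms: none
Why: Fluoride cleavage of the two aryl silyl ethers, buffered with acetic acid, should avoid phenoxide-triggered opening (quinone methide formation) of the cis-dihydrobenzofuran and of the benzylic oxolane ether, so no stereocentre is disturbed.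

## Compound list

1 | vanillin | COc1cc(C=O)ccc1O | starting material
2 | 3-methoxy-4-(triisopropylsilyloxy)benzaldehyde | COc1cc(C=O)ccc1O[Si](C(C)C)(C(C)C)C(C)C | intermediate
3 | [3-methoxy-4-(triisopropylsilyloxy)phenyl]methanol | COc1cc(CO)ccc1O[Si](C(C)C)(C(C)C)C(C)C | intermediate
4 | 4-bromo-2-methoxyphenol | COc1cc(Br)ccc1O | starting material
5 | 4-bromo-2-iodo-6-methoxyphenol | COc1cc(Br)cc(I)c1O | intermediate
6 | 5-bromo-1-iodo-3-methoxy-2-{[3-methoxy-4-(triisopropylsilyloxy)phenyl]methoxy}benzene | COc1cc(Br)cc(I)c1OCc1ccc(O[Si](C(C)C)(C(C)C)C(C)C)c(OC)c1 | intermediate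
7 | ethyl diazoacetate | CCOC(=O)C=[N+]=[N-] | starting material
8 | ethyl 2-(5-bromo-3-methoxy-2-{[3-methoxy-4-(triisopropylsilyloxy)phenyl]methoxy}phenyl)-2-diazoacetate | CCOC(=O)C(=[N+]=[N-])c1cc(Br)cc(OC)c1OCc1ccc(O[Si](C(C)C)(C(C)C)C(C)C)c(OC)c1 | intermediate
9 | ethyl (2R,3S)-5-bromo-7-methoxy-2-[3-methoxy-4-(triisopropylsilyloxy)phenyl]-2,3-dihydro-1-benzofuran-3-carboxylate (cis) | Brc1cc(OC)c2c(c1)[C@H](C(=O)OCC)[C@H](c1ccc(O[Si](C(C)C)(C(C)C)C(C)C)c(OC)c1)O2 | intermediate
10 | propargyl alcohol | C#CCO | starting material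
11 | ethyl (2R,3S)-5-(3-hydroxyprop-1-yn-1-yl)-7-methoxy-2-[3-methoxy-4-(triisopropylsilyloxy)phenyl]-2,3-dihydro-1-benzofuran-3-carboxylate | OCC#Cc1cc(OC)c2c(c1)[C@H](C(=O)OCC)[C@H](c1ccc(O[Si](C(C)C)(C(C)C)C(C)C)c(OC)c1)O2 | intermediate
12 | ethyl (2R,3S)-7-methoxy-2-[3-methoxy-4-(triisopropylsilyloxy)phenyl]-5-(3-oxoprop-1-yn-1-yl)-2,3-dihydro-1-benzofuran-3-carboxylate | O=CC#Cc1cc(OC)c2c(c1)[C@H](C(=O)OCC)[C@H](c1ccc(O[Si](C(C)C)(C(C)C)C(C)C)c(OC)c1)O2 | intermediate
13 | homovanillic acid | COc1cc(CC(=O)O)ccc1O | starting material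
14 | triisopropylsilyl 2-[3-methoxy-4-(triisopropylsilyloxy)phenyl]acetate | COc1cc(CC(=O)O[Si](C(C)C)(C(C)C)C(C)C)ccc1O[Si](C(C)C)(C(C)C)C(C)C | intermediate
15 | 2-[3-methoxy-4-(triisopropylsilyloxy)phenyl]acetic acid | COc1cc(CC(=O)O)ccc1O[Si](C(C)C)(C(C)C)C(C)C | intermediate
16 | tris(trimethylsilyloxy)ethylene | C[Si](C)(C)OC=C(O[Si](C)(C)C)O[Si](C)(C)C | starting material
17 | 2-[3-methoxy-4-(triisopropylsilyloxy)phenyl]acetyl chloride | COc1cc(CC(=O)Cl)ccc1O[Si](C(C)C)(C(C)C)C(C)C | intermediate
18 | trimethylsilyl 4-[3-methoxy-4-(triisopropylsilyloxy)phenyl]-3-oxo-2-(trimethylsilyloxy)butanoate (racemic) | COc1cc(CC(=O)C(O[Si](C)(C)C)C(=O)O[Si](C)(C)C)ccc1O[Si](C(C)C)(C(C)C)C(C)C | intermediate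
19 | 1-hydroxy-3-[3-methoxy-4-(triisopropylsilyloxy)phenyl]propan-2-one | COc1cc(CC(=O)CO)ccc1O[Si](C(C)C)(C(C)C)C(C)C | intermediate
20 | ethyl (2R,3S)-5-[(4S)-3-formyl-4-hydroxy-4-{[3-methoxy-4-(triisopropylsilyloxy)phenyl]methyl}-4,5-dihydrofuran-2-yl]-7-methoxy-2-[3-methoxy-4-(triisopropylsilyloxy)phenyl]-2,3-dihydro-1-benzofuran-3-carboxylate | COc1cc(C[C@@]2(O)COC(c3cc(OC)c4c(c3)[C@H](C(=O)OCC)[C@H](c3ccc(O[Si](C(C)C)(C(C)C)C(C)C)c(OC)c3)O4)=C2C=O)ccc1O[Si](C(C)C)(C(C)C)C(C)C | intermediate
21 | ethyl (2R,3S)-5-[(2R,3R,4S)-3-formyl-4-hydroxy-4-{[3-methoxy-4-(triisopropylsilyloxy)phenyl]methyl}oxolan-2-yl]-7-methoxy-2-[3-methoxy-4-(triisopropylsilyloxy)phenyl]-2,3-dihydro-1-benzofuran-3-carboxylate (all-cis oxolane) | COc1cc(C[C@@]2(O)CO[C@@H](c3cc(OC)c4c(c3)[C@H](C(=O)OCC)[C@H](c3ccc(O[Si](C(C)C)(C(C)C)C(C)C)c(OC)c3)O4)[C@H]2C=O)ccc1O[Si](C(C)C)(C(C)C)C(C)C | intermediate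
22 | (3S,4R,5R)-5-[(2R,3R)-3-(hydroxymethyl)-7-methoxy-2-[3-methoxy-4-(triisopropylsilyloxy)phenyl]-2,3-dihydro-1-benzofuran-5-yl]-4-(hydroxymethyl)-3-{[3-methoxy-4-(triisopropylsilyloxy)phenyl]methyl}oxolan-3-ol | COc1cc(C[C@@]2(O)CO[C@@H](c3cc(OC)c4c(c3)[C@H](CO)[C@H](c3ccc(O[Si](C(C)C)(C(C)C)C(C)C)c(OC)c3)O4)[C@H]2CO)ccc1O[Si](C(C)C)(C(C)C)C(C)C | intermediate
23 | (3S,4R,5R)-5-[(2R,3R)-2-(4-hydroxy-3-methoxyphenyl)-3-(hydroxymethyl)-7-methoxy-2,3-dihydro-1-benzofuran-5-yl]-3-[(4-hydroxy-3-methoxyphenyl)methyl]-4-(hydroxymethyl)oxolan-3-ol | COc1cc(C[C@@]2(O)CO[C@@H](c3cc(OC)c4c(c3)[C@H](CO)[C@H](c3ccc(O)c(OC)c3)O4)[C@H]2CO)ccc1O | target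

## Step count and risks

Total step count: 13. Longest linear sequence: 10 steps (1, 2, 4, 5, 6, 7, 8, 11, 12, 13).

Steps most likely to fail:

**Step 11 (the proposed new method).** The allenamine may be protonated before it closes the ring, which stalls the sequence at an acyclic β-alkoxy enal. Facial selectivity at the ketone may be poor or reversed. The benzylic enol of the ketone may add through carbon, and the catalyst may be consumed by aza-Michael addition to the ynal or be released slowly from the product iminium ion. The fallback sets out from 12 and 19 and uses the known achiral tertiary-amine-mediated oxa-Michael/aldol annulation of α-hydroxy ketones with activated alkynes (DABCO, 20 mol %, CH2Cl2, 0 °C). Without stereocontrol at the carbinol carbon this should give 20 together with its diastereomer, the (4R)-epimer F1. Because of the two dihydrobenzofuran stereocentres these are diastereomers, which are separated by preparative HPLC. The route is rejoined at compound 20.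

**Step 12.** The tetrasubstituted, donor–acceptor-substituted alkene may resist hydrogenation. Traces of acid from the iridium catalyst may dehydrate the tertiary alcohol toward a furan. The all-cis aldehyde may epimerise at its α-carbon, or undergo retro-aldol opening, before the hydride arrives. The fallback reverses the order of the two reductions and sets out from compound 20. Luche reduction (NaBH4, CeCl3·7H2O, MeOH, −78 °C) removes the deactivating formyl group and should give the allylic alcohol F2, in which no epimerisable centre exists. Hydroxyl-directed hydrogenation of this electron-rich enol ether with [Rh(nbd)(dppb)]BF4 (H2, CH2Cl2, base-washed glassware) should then give the all-cis ester diol F3. LiAlH4 (THF, 0 °C) reduces the remaining ester and returns the route at compound 22.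

**Step 5.** The diazo group may be lost by palladium-carbene formation and dimerisation, oxidative addition next to the bulky ortho benzyloxy group may be slow, and the C–Br bond may begin to react if the mixture is warmed. The fallback sets out from compound 6. Negishi coupling with the Reformatsky reagent ethyl bromozincacetate (Pd(PPh3)4, THF, 50 °C, selective for the iodide) should give the arylacetate F4. Regitz diazo transfer (p-ABSA, DBU, MeCN, 0 °C to rt) then installs the diazo group and returns the route at compound 8.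

## Further compounds

F1 | step 11 | ethyl (2R,3S)-5-[(4R)-3-formyl-4-hydroxy-4-{[3-methoxy-4-(triisopropylsilyloxy)phenyl]methyl}-4,5-dihydrofuran-2-yl]-7-methoxy-2-[3-methoxy-4-(triisopropylsilyloxy)phenyl]-2,3-dihydro-1-benzofuran-3-carboxylate | COc1cc(C[C@]2(O)COC(c3cc(OC)c4c(c3)[C@H](C(=O)OCC)[C@H](c3ccc(O[Si](C(C)C)(C(C)C)C(C)C)c(OC)c3)O4)=C2C=O)ccc1O[Si](C(C)C)(C(C)C)C(C)C
F2 | step 12 | ethyl (2R,3S)-5-[(4S)-4-hydroxy-3-(hydroxymethyl)-4-{[3-methoxy-4-(triisopropylsilyloxy)phenyl]methyl}-4,5-dihydrofuran-2-yl]-7-methoxy-2-[3-methoxy-4-(triisopropylsilyloxy)phenyl]-2,3-dihydro-1-benzofuran-3-carboxylate | COc1cc(C[C@@]2(O)COC(c3cc(OC)c4c(c3)[C@H](C(=O)OCC)[C@H](c3ccc(O[Si](C(C)C)(C(C)C)C(C)C)c(OC)c3)O4)=C2CO)ccc1O[Si](C(C)C)(C(C)C)C(C)C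
F3 | step 12 | ethyl (2R,3S)-5-[(2R,3R,4S)-4-hydroxy-3-(hydroxymethyl)-4-{[3-methoxy-4-(triisopropylsilyloxy)phenyl]methyl}oxolan-2-yl]-7-methoxy-2-[3-methoxy-4-(triisopropylsilyloxy)phenyl]-2,3-dihydro-1-benzofuran-3-carboxylate | COc1cc(C[C@@]2(O)CO[C@@H](c3cc(OC)c4c(c3)[C@H](C(=O)OCC)[C@H](c3ccc(O[Si](C(C)C)(C(C)C)C(C)C)c(OC)c3)O4)[C@H]2CO)ccc1O[Si](C(C)C)(C(C)C)C(C)C
F4 | step 5 | ethyl 2-(5-bromo-3-methoxy-2-{[3-methoxy-4-(triisopropylsilyloxy)phenyl]methoxy}phenyl)acetate | CCOC(=O)Cc1cc(Br)cc(OC)c1OCc1ccc(O[Si](C(C)C)(C(C)C)C(C)C)c(OC)c1
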